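Time comes first here: the mark in these questions arrives very early in the run.

| flask | left-handed substrate | right-handed substrate | partner | precatalyst | remark |
|---|---|---|---|---|---|
| blue | 0.26 M | 0.26 M | 1.5 equiv | 0.1 mol% | run made earlier |
| violet | 0.26 M | 0.26 M | 2.4 equiv | 0.1 mol% | run made earlier |
| grey | 0.26 M | 0.26 M | 1.1 equiv | 0.2 mol% | run made earlier |
| flask | 0.26 M | 0.26 M | 1.10 equiv | 0.1 mol% |  |

| run | time / min | left-handed product / % |
|---|---|---|
| blue | 0.250 | 7.4 |
| blue | 0.833 | 24.2 |
| blue | 1.33 | 28.7 |
| blue | 2.00 | 32.6 |
| blue | 3.00 | 34.1 |
| violet | 0.667 | 29.0 |
| violet | 1.33 | 34.6 |
| violet | 2.00 | 35.8 |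
| violet | 2.50 | 35.1 |
| violet | 3.00 | 34.8 |
| grey | 0.667 | 23.9 |
| grey | 1.33 | 31.5 |
| grey | 2.00 | 34.1 |
| grey | 2.50 | 36.4 |
| grey | 3.00 | 35.5 |

(standard deviation of a reading: 0.5 percentage points)

- free catalyst is single-handed; left-handed substrate and right-handed substrate are mirror images of each other, charged as a racemate, each of them at the stated concentration
- steps that have been proposed: free catalyst + left-handed substrate <-> catalyst intermediate A; free catalyst + right-handed substrate <-> catalyst intermediate B; partner + catalyst intermediate A -> free catalyst + left-handed product; partner + catalyst intermediate B -> free catalyst + right-handed product; partner + precatalyst -> free catalyst + spent reagent; partner + free catalyst -> spent catalyst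

* factor on the rate of making left-handed product when 5.0% of the left-handed substrate and right-handed substrate together are converted if partner is charged twice over
* factor on the rate when 5.0% of the left-handed substrate and right-handed substrate together are converted if precatalyst is charged at 1 mol% instead

Blue had passed the mark by its first reading, with 7.4% left-handed product after 0.250 min. The mark of 5.0% was a fraction 0.147 of blue's last reading.

The bench rule says that rate follows the catalyst charged, so the new loading should give a factor of 10.0. That rule assumes the catalyst is already working at the mark. Here, though, partner has to convert precatalyst first, and a heavier charge reaches the mark sooner, possibly before that conversion has got far. I did not try to read the length of this start-up from these runs, so I took its limit.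

While precatalyst is still feeding the round at a steady rate, working catalyst grows with time, and product grows with the square of time. Its acceleration goes with the loading and with the square of the partner. At a fixed conversion the rate then goes with the square root of that acceleration. I called this square root the start-up factor, and for the new loading it is 3.16.

For doubled partner the same reckoning gives 2.00, which is also what the bench rule gives for a rate first order in partner. I committed to about 2.00 for partner and to a little over 3.16 for loading.

The forecast gave 2 and 8.5, in its words “somewhat under tenfold”. The simulation gave 2.08 and 3.85.

    free catalyst + left-handed substrate ⇌ catalyst intermediate A (K = 3.90 M⁻¹, k = 19000 M⁻¹ s⁻¹)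
    free catalyst + right-handed substrate ⇌ catalyst intermediate B (K = 3.30 M⁻¹, k = 11000 M⁻¹ s⁻¹)
    partner + catalyst intermediate A → free catalyst + left-handed product (k = 330 M⁻¹ s⁻¹)
    partner + catalyst intermediate B → free catalyst + right-handed product (k = 130 M⁻¹ s⁻¹)
    partner + precatalyst → free catalyst + spent reagent (k = 0.140 M⁻¹ s⁻¹)
    partner + free catalyst → spent catalyst (k = 0.270 M⁻¹ s⁻¹)

In this flask the loading factor 3.85 came out above the start-up factor 3.16 and below 10.0, and the partner factor was 2.08 against 2.00. One effect on the rate at the mark in this flask was the way back from catalyst intermediate B to free catalyst and right-handed substrate: the same run without that way back gave 0.0457 times the actual rate. With partner as charged, precatalyst turned over at 2.4 min⁻¹, a half-life of 0.289 min, longer than the 0.211 min this flask took to reach the mark. After 0.300 min, precatalyst in this flask still stood at 50.8% of the catalyst charged.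

All runs stem from a simulated flask for an exercise; scatter was added.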